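**Ash run.** We start from the ash run.

all flasks: starting material 18 mM; precatalyst 0.90 mM
- ash: reagent 36 mM (fed, over 25 s); run made earlier
- flask: reagent 18.0 mM (fed, over 25 s); time 2.5 min

ash run (percent of the starting material charged)

| time / s | starting material / % | product / % |
|---|---|---|
| 10.0 | 85.1 | 0.4 |
| 12.0 | 76.1 | 0.1 |
| 15.0 | 68.2 | 0.4 |

(each reading ± 1 percentage point)

- steps thought possible: free catalyst + open intermediate <-> catalyst intermediate; precatalyst <-> free catalyst; reagent + catalyst intermediate -> free catalyst + product; starting material + free catalyst <-> free catalyst + open intermediate

- amount of starting material in percent of the starting material charged, at 15 s, 50 s, 1.5 min and 2.5 min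

In the ash run at 15.0 s, product reads 0.4% with a scatter of 1 percentage point, so the starting material lost so far has gone to something other than product, which among the steps thought possible means open intermediate or catalyst intermediate. That opening step, under free catalyst, holds no reagent. We therefore carry the early curve over to the new flask, although it has half the reagent.

**Mean constant.** We replace the curved fall by one first-order decay that leaves the same fraction at the last reading: ln(charged/left) divided by the time. This gives 0.0255 s⁻¹. This mean loss constant treats the loss as pseudo-first-order. For the new flask it gives 68.2% at 15 s, 27.9% at 50 s and 2.18% at 2.5 min.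

**Weak link.** The constancy is the weak link. Between 10.0 s and 15.0 s the readings give 0.0443 s⁻¹, more than the mean, which is the lag expected while precatalyst releases free catalyst. Continuing from the last reading at this steeper constant gives 14.5% at 50 s. But neither constant contains the way back of the opening step, which works against the loss, so at 50 s we commit to the higher of the two values, 27.9%.

**Result.** The forecast gives 68%, 32%, 19% and 12%, its value at 50 s standing above our 27.9%, and says “the late values are rough”. The new flask gives 68.8%, 23.8%, 17.4% and 10.9%.

    free catalyst + open intermediate ⇌ catalyst intermediate (K = 240 L mol⁻¹, k = 22.5 L mol⁻¹ s⁻¹)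
    precatalyst ⇌ free catalyst (K = 3.47, k = 0.0182 s⁻¹)
    reagent + catalyst intermediate → free catalyst + product (k = 57.8 L mol⁻¹ s⁻¹)
    starting material + free catalyst ⇌ free catalyst + open intermediate (K = 2.98, k = 266 L mol⁻¹ s⁻¹)

**Way back.** Over 2.5 min the new flask's mean loss constant is 0.0148 s⁻¹, less than 0.0255 s⁻¹. The way back from open intermediate, together with the time allowed, holds up the remainder: without that way back 0% remains, and at 25.0 min 0.199% remains. The slow start of the catalyst is a part of the story: the same flask without it leaves 7.96%, a mean loss constant of 0.0169 s⁻¹, still less than 0.0255 s⁻¹.

All runs come from a simulation from invented constants, noise included.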